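The 2-arylbenzofuran is cut at the bond between furan C2 and C8 of the chromene ring. Because C2 lies between O1 and C3 of the furan ring, the C2=C3 unit is traced back to the triple bond of an o-ethynylphenol whose hydroxyl is the future O1. A Pd/Cu alkynylation of 8-iodochromene 13 with o-ethynylphenol 5 forms the C2–C8 bond, and the neighbouring phenol then adds to the alkyne (O1–C2, 5-endo-dig) in the same flask. One operation joins the two halves and creates the furan ring; the precursor 5 contains no heterocycle. Both remaining phenols travel as MOM ethers, removed last.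

Key step: step 8

Remark: the target has no stereocentre and no stereogenic double bond, so no stereocontrol is needed; only the transient o-quinone methide 12 carries a double-bond descriptor. Compounds 1 and 6 and all reagents named are taken to be catalogue chemicals.

Step 1
Reactants: 1 5-bromo-2,4-dihydroxybenzaldehyde
Product: 2 5-bromo-2-hydroxy-4-(methoxymethoxy)benzaldehyde
Conditions: MOMCl (1.05 equiv), K2CO3, acetone, 0 °C to rt
Reagents that add atoms: chloromethyl methyl ether, COCCl
Why: Chemoselective Williamson-type MOM ether formation, in which the 4-OH (more acidic, not chelated) should react while the 2-OH stays locked in its hydrogen bond to the formyl group.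

Step 2
Reactants: 2 5-bromo-2-hydroxy-4-(methoxymethoxy)benzaldehyde
Product: 3 2-hydroxy-4-(methoxymethoxy)-5-(3-methylbut-2-en-1-yl)benzaldehyde
Conditions: tributyl(3-methylbut-2-en-1-yl)stannane (1.3 equiv), Pd(PPh3)4 (5 mol %), DMF, 100 °C
Reagents that add atoms: tributyl(3-methylbut-2-en-1-yl)stannane, CC(C)=CC[Sn](CCCC)(CCCC)CCCC
Why: Stille cross-coupling under neutral conditions, which keeps the phenol para to bromine unionised so that oxidative addition stays feasible, with reductive elimination at the less hindered allyl terminus expected to give the linear prenyl arene while aldehyde, phenol and MOM ether are tolerated.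

Step 3
Reactants: 3 2-hydroxy-4-(methoxymethoxy)-5-(3-methylbut-2-en-1-yl)benzaldehyde
Product: 5 2-ethynyl-5-(methoxymethoxy)-4-(3-methylbut-2-en-1-yl)phenol, via diazoalkene 4 (not isolated)
Conditions: Ohira–Bestmann reagent (1.8 equiv), K2CO3 (3 equiv), MeOH, 0 °C to rt
Reagents that add atoms: dimethyl (1-diazo-2-oxopropyl)phosphonate, CC(=O)C(=[N+]=[N-])P(=O)(OC)OC
Why: Seyferth–Gilbert homologation in its Ohira–Bestmann form, in which the diazomethylphosphonate anion released by methanolysis adds to the aldehyde, loses dimethyl phosphate to give diazoalkene 4 and then N2 with 1,2-H shift to the terminal alkyne, the MOM ether and prenyl group being inert to K2CO3/MeOH.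

Step 4
Reactants: 6 resorcinol
Product: 7 3-(methoxymethoxy)phenol
Conditions: resorcinol (2.5 equiv), MOMCl (1.0 equiv), K2CO3, acetone, 0 °C to rt
Reagents that add atoms: chloromethyl methyl ether, COCCl
Why: Statistical mono-protection by Williamson-type MOM ether formation with resorcinol in excess, the surplus diol being removed by aqueous wash and any bis-ether by chromatography.

Step 5
Reactants: 7 3-(methoxymethoxy)phenol
Product: 8 2-iodo-5-(methoxymethoxy)phenol
Conditions: I2 (1.0 equiv), NaHCO3, THF/H2O (1:1), 0 °C
Reagents that add atoms: iodine, II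
Why: Electrophilic aromatic iodination, expected at the carbon ortho to the free OH and para to the MOM ether as is usual for 3-alkoxyphenols under these conditions, since the site para to OH is flanked by the MOM ether and the site between both oxygens is the most hindered.

Step 6
Reactants: 8 2-iodo-5-(methoxymethoxy)phenol
Product: 9 1-iodo-4-(methoxymethoxy)-2-[(2-methylbut-3-yn-2-yl)oxy]benzene
Conditions: 3-chloro-3-methylbut-1-yne (1.5 equiv), DBU, CuCl2·2H2O (1 mol %), MeCN, 0 °C
Reagents that add atoms: 3-chloro-3-methylbut-1-yne, CC(C)(Cl)C#C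
Why: Copper-catalysed O-propargylation of a phenol with a tertiary propargylic chloride, which should proceed at 0 °C even with an ortho-substituted phenol and leave the aryl iodide untouched.

Step 7
Reactants: 9 1-iodo-4-(methoxymethoxy)-2-[(2-methylbut-3-yn-2-yl)oxy]benzene
Product: 13 8-iodo-5-(methoxymethoxy)-2,2-dimethyl-2H-chromene, via allenyl dienone 10 (not isolated), via allenylphenol 11 (not isolated), via o-quinone methide 12 (not isolated)
Conditions: PhNEt2, 150 °C
Reagents that add atoms: none
Why: Aromatic propargyl Claisen rearrangement cascade, in which the [3,3] shift goes to the only free ortho carbon (the other bears iodine) to give dienone 10, tautomerisation gives 11, a 1,5-H shift gives 12 and an oxa-6π electrocyclisation closes the 2,2-dimethylpyran ring with its oxygen next to the iodine.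

Step 8
Reactants: 5 2-ethynyl-5-(methoxymethoxy)-4-(3-methylbut-2-en-1-yl)phenol; 13 8-iodo-5-(methoxymethoxy)-2,2-dimethyl-2H-chromene
Product: 15 6-(methoxymethoxy)-2-[5-(methoxymethoxy)-2,2-dimethyl-2H-chromen-8-yl]-5-(3-methylbut-2-en-1-yl)-1-benzofuran, via diarylalkyne 14 (not isolated)
Conditions: PdCl2(PPh3)2 (5 mol %), CuI (5 mol %), Et3N, degassed DMF, slow addition of 5 at rt, then 70 °C
Reagents that add atoms: none
Why: Pd(0) inserts into the C8–I bond of 13, the copper acetylide of 5 transmetalates and reductive elimination forms the C(sp)–C(sp2) bond that becomes C2(furan)–C8(chromene), giving diarylalkyne 14; the ortho-phenol oxygen then adds across the Pd(II)/Cu(I)-activated triple bond and protodemetalation releases the benzofuran. The closest known reaction type is the domino Sonogashira coupling/cycloisomerisation of o-ethynylphenols with aryl halides to 2-arylbenzofurans. The furan ring closes in the 5-endo-dig mode (O1 onto the distal alkyne carbon), the only accessible mode because attack at the proximal carbon would be 4-exo. No stereocentre is formed. The step needs cross-coupling to outrun Glaser dimerisation and premature cycloisomerisation of 5, which the reactive aryl iodide, exclusion of oxygen and slow addition of 5 at rt before warming should secure; Heck insertion into the trisubstituted prenyl and cis-disubstituted chromene alkenes should not compete with transmetalation, and the MOM ethers keep the other two phenols out of play.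

Step 9
Reactants: 15 6-(methoxymethoxy)-2-[5-(methoxymethoxy)-2,2-dimethyl-2H-chromen-8-yl]-5-(3-methylbut-2-en-1-yl)-1-benzofuran
Product: 16 kanzonol V
Conditions: HCl (ca. 1 M in MeOH), 40 °C
Reagents that add atoms: none
Why: Acid-catalysed acetal exchange (methanolysis of both aryl MOM ethers), which under dilute acid at moderate temperature should release the two phenols without touching the prenyl group, the chromene or the benzofuran.

Compound list
1 | 5-bromo-2,4-dihydroxybenzaldehyde | O=Cc1cc(Br)c(O)cc1O | starting material
2 | 5-bromo-2-hydroxy-4-(methoxymethoxy)benzaldehyde | COCOc1cc(O)c(C=O)cc1Br | intermediate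
3 | 2-hydroxy-4-(methoxymethoxy)-5-(3-methylbut-2-en-1-yl)benzaldehyde | COCOc1cc(O)c(C=O)cc1CC=C(C)C | intermediate
4 | 2-(2-diazoethenyl)-5-(methoxymethoxy)-4-(3-methylbut-2-en-1-yl)phenol (diazoalkene) | COCOc1cc(O)c(C=C=[N+]=[N-])cc1CC=C(C)C | intermediate (not isolated)
5 | 2-ethynyl-5-(methoxymethoxy)-4-(3-methylbut-2-en-1-yl)phenol | COCOc1cc(O)c(C#C)cc1CC=C(C)C | intermediate
6 | resorcinol (benzene-1,3-diol) | Oc1cccc(O)c1 | starting material
7 | 3-(methoxymethoxy)phenol | COCOc1cccc(O)c1 | intermediate
8 | 2-iodo-5-(methoxymethoxy)phenol | COCOc1ccc(I)c(O)c1 | intermediate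
9 | 1-iodo-4-(methoxymethoxy)-2-[(2-methylbut-3-yn-2-yl)oxy]benzene | COCOc1ccc(I)c(OC(C)(C)C#C)c1 | intermediate
10 | 2-iodo-5-(methoxymethoxy)-6-(3-methylbuta-1,2-dien-1-yl)cyclohexa-2,4-dien-1-one (allenyl dienone, racemic) | COCOC1=CC=C(I)C(=O)C1C=C=C(C)C | intermediate (not isolated)
11 | 6-iodo-3-(methoxymethoxy)-2-(3-methylbuta-1,2-dien-1-yl)phenol (allenylphenol) | COCOc1ccc(I)c(O)c1C=C=C(C)C | intermediate (not isolated)
12 | (6Z)-2-iodo-5-(methoxymethoxy)-6-(3-methylbut-2-en-1-ylidene)cyclohexa-2,4-dien-1-one (o-quinone methide) | COCOC1=CC=C(I)C(=O)/C1=C\C=C(C)C | intermediate (not isolated)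
13 | 8-iodo-5-(methoxymethoxy)-2,2-dimethyl-2H-chromene | COCOc1ccc(I)c2OC(C)(C)C=Cc12 | intermediate
14 | 2-{[5-(methoxymethoxy)-2,2-dimethyl-2H-chromen-8-yl]ethynyl}-5-(methoxymethoxy)-4-(3-methylbut-2-en-1-yl)phenol (diarylalkyne) | COCOc1cc(O)c(C#Cc2ccc(OCOC)c3C=CC(C)(C)Oc23)cc1CC=C(C)C | intermediate (not isolated)
15 | 6-(methoxymethoxy)-2-[5-(methoxymethoxy)-2,2-dimethyl-2H-chromen-8-yl]-5-(3-methylbut-2-en-1-yl)-1-benzofuran | COCOc1cc2oc(-c3ccc(OCOC)c4C=CC(C)(C)Oc34)cc2cc1CC=C(C)C | intermediate
16 | kanzonol V, 2-(5-hydroxy-2,2-dimethyl-2H-chromen-8-yl)-5-(3-methylbut-2-en-1-yl)-1-benzofuran-6-ol | CC(C)=CCc1cc2cc(-c3ccc(O)c4c3OC(C)(C)C=C4)oc2cc1O | target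

Total step count: 9
Longest linear sequence: 6 steps (steps 4, 5, 6, 7, 8, 9)

Steps most likely to fail

1. Step 8 (key step). What may go wrong: oxidative homodimerisation of the terminal alkyne, cycloisomerisation of 5 before it has coupled, or slow oxidative addition into the electron-rich, ortho-alkoxylated C–I bond. Fallback (ring first, bond second): setting out from 5, copper-catalysed 5-endo-dig cycloisomerisation (CuI, Et3N, DMF, 80 °C) should give 6-(methoxymethoxy)-5-(3-methylbut-2-en-1-yl)-1-benzofuran F1. Deprotonation at the kinetically most acidic C2–H (n-BuLi, THF, −78 °C) gives [6-(methoxymethoxy)-5-(3-methylbut-2-en-1-yl)-1-benzofuran-2-yl]lithium F2. Transmetalation with ZnCl2 gives the corresponding benzofuran-2-ylzinc chloride F3. Negishi coupling of this with iodide 13 (Pd(PPh3)4, THF, 50 °C) forms the same C2–C8 bond and returns to the route at 15.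

2. Step 3. What may go wrong: the substrate reacts as its phenoxide, which lowers the electrophilicity of the formyl group, so that addition of the diazophosphonate anion stalls while the reagent decomposes. Fallback (Corey–Fuchs sequence): setting out from 3, Ramirez dibromo-olefination (CBr4, PPh3, Et3N, CH2Cl2, 0 °C) should give 2-(2,2-dibromoethenyl)-5-(methoxymethoxy)-4-(3-methylbut-2-en-1-yl)phenol F4. Treatment with n-BuLi (3.3 equiv, THF, −78 °C to 0 °C; bromine–lithium exchange and 1,2-shift), then aqueous NH4Cl, returns to the route at 5.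

3. Step 9. What may go wrong: acid-induced addition of the liberated ortho-phenol to the prenyl double bond (chroman formation) or acid-promoted addition to the chromene double bond, competing with acetal cleavage. Fallback (non-protic acetal-to-silyl exchange): setting out from 15, TMSOTf/2,2′-bipyridyl (MeCN, 0 °C) should convert both aryl MOM ethers into the bis(trimethylsilyl) ether of kanzonol V F5. Desilylation with K2CO3 in MeOH at rt returns to the route at 16.

Further compounds
F1 | step 8 | 6-(methoxymethoxy)-5-(3-methylbut-2-en-1-yl)-1-benzofuran | COCOc1cc2occc2cc1CC=C(C)C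
F2 | step 8 | [6-(methoxymethoxy)-5-(3-methylbut-2-en-1-yl)-1-benzofuran-2-yl]lithium | [Li]c1cc2cc(CC=C(C)C)c(OCOC)cc2o1
F3 | step 8 | [6-(methoxymethoxy)-5-(3-methylbut-2-en-1-yl)-1-benzofuran-2-yl]zinc chloride | Cl[Zn]c1cc2cc(CC=C(C)C)c(OCOC)cc2o1
F4 | step 3 | 2-(2,2-dibromoethenyl)-5-(methoxymethoxy)-4-(3-methylbut-2-en-1-yl)phenol | COCOc1cc(O)c(C=C(Br)Br)cc1CC=C(C)C
F5 | step 9 | 2-[2,2-dimethyl-5-(trimethylsilyloxy)-2H-chromen-8-yl]-5-(3-methylbut-2-en-1-yl)-6-(trimethylsilyloxy)-1-benzofuran | CC(C)=CCc1cc2cc(-c3ccc(O[Si](C)(C)C)c4C=CC(C)(C)Oc34)oc2cc1O[Si](C)(C)C
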